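**Strategy.** The dimer is cut at the spiro cyclohexene into dehydrozaluzanin C (cyclopentanone half, C1′–C15′) and a bicyclic 3-vinylcyclopentenone diene (cyclopentenone half, C1–C15) in which a C6 hydroxyl and a trans C7 ethynyl group stand in for the lactone. After endo Diels–Alder union and a 1,3-proton shift, the key step closes the last ring, the α-methylene-γ-butyrolactone O–C6–C7–C11–C12: palladium-catalysed cyclocarbonylation makes an alkoxycarbonylpalladium unit on O6 whose 5-exo-dig insertion into the C11≡C13 alkyne forges C11–C12. It exploits the trans O6/C7-ethynyl pair on the seven-membered ring; a Mannich base masks the C4 methylene to the end.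

Key step: step 15

Remark: dehydrocostus lactone (16) is taken as a purchasable natural product. Atoms carry guaianolide numbers (primed in the cyclopentanone half) and α/β as in that series (H-7, H-1′, H-5′ α). The cyclopentenone half of the target has H-5 β (cis to H-6) and H-10 α, which is why it is built de novo and not from 16.

Step 1
Reactants: 1 2,3-dibromoprop-1-ene; 2 allylmagnesium bromide
Product: 3 2-bromohexa-1,5-diene
Conditions: Et2O, 0 °C to rt
Reagents that add atoms: none
Why: Allyl Grignard coupling at the allylic C–Br bond of 1 (SN2 or SN2′, both leading to 3) leaves the vinylic bromide untouched.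

Step 2
Reactants: 3 2-bromohexa-1,5-diene; 4 (Z)-but-2-ene-1,4-diol
Product: 5 (2E)-6-bromohepta-2,6-dien-1-ol
Conditions: second-generation Grubbs catalyst (3 mol %), 4 (4 equiv), CH2Cl2, 40 °C
Reagents that add atoms: none
Why: Olefin cross-metathesis of the terminal alkene of 3 with excess 4 should give the E allylic alcohol under thermodynamic control, the 2-bromoalkene being inert to the ruthenium carbene.

Step 3
Reactants: 5 (2E)-6-bromohepta-2,6-dien-1-ol
Product: 6 [(2S,3S)-3-(3-bromobut-3-en-1-yl)oxiran-2-yl]methanol
Conditions: Ti(OiPr)4 (10 mol %), L-(+)-diethyl tartrate (12 mol %), t-BuOOH, 4 Å MS, CH2Cl2, −20 °C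
Reagents that add atoms: tert-butyl hydroperoxide, CC(C)(C)OO
Why: Sharpless asymmetric epoxidation delivers oxygen to one enantioface of the E allylic alcohol and sets both epoxide carbons as 2S,3S, while the electron-poor bromoalkene is not epoxidised.

Step 4
Reactants: 6 [(2S,3S)-3-(3-bromobut-3-en-1-yl)oxiran-2-yl]methanol
Product: 7 (2R,3S)-6-bromo-3-[(trimethylsilyl)ethynyl]hept-6-ene-1,2-diol
Conditions: Et2AlC≡CSiMe3 (3 equiv, made in the flask from Me3SiC≡CH, n-BuLi and Et2AlCl), toluene, 0 °C to rt; aqueous Rochelle salt
Reagents that add atoms: diethyl[(trimethylsilyl)ethynyl]aluminium, CC[Al](CC)C#C[Si](C)(C)C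
Why: Alkoxide-directed SN2 opening of a 2,3-epoxy alcohol by an alkynylalane occurs at C3 and creates the future C7 centre with inversion.

Step 5
Reactants: 7 (2R,3S)-6-bromo-3-[(trimethylsilyl)ethynyl]hept-6-ene-1,2-diol
Product: 8 (2S)-5-bromo-2-[(trimethylsilyl)ethynyl]hex-5-enal
Conditions: NaIO4, THF/pH 7 buffer, 0 °C; used at once
Reagents that add atoms: none
Why: Periodate glycol cleavage (Malaprade reaction) removes C1 as formaldehyde at neutral pH and should leave the α-alkynyl stereocentre intact if the aldehyde is used immediately.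

Step 6
Reactants: 9 3-ethoxycyclopent-2-en-1-one; 8 (2S)-5-bromo-2-[(trimethylsilyl)ethynyl]hex-5-enal
Product: 10 Felkin-type anti aldol adduct (5S,1′S,2′S; full name in the list)
Conditions: LiN(iPr)2, THF, −78 °C; then 8, −78 °C; AcOH quench at −78 °C
Reagents that add atoms: none
Why: The kinetic α′-lithium enolate of the vinylogous ester (Stork–Danheiser regiochemistry) adds through a Zimmerman–Traxler chair, the ring-locked E enolate giving the anti aldol (C5/C6) and adding in the Felkin–Anh sense with the slim alkynyl group as medium substituent, so C5 and C6 are both set from C7.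

Step 7
Reactants: 10 aldol adduct
Product: 11 triethylsilyl ether of 10
Conditions: Et3SiOSO2CF3, 2,6-lutidine, CH2Cl2, −78 °C
Reagents that add atoms: triethylsilyl trifluoromethanesulfonate, CC[Si](CC)(CC)OS(=O)(=O)C(F)(F)F
Why: Low-temperature silylation with a silyl triflate and a hindered pyridine protects the hydroxyl before retro-aldol or epimerisation at C5 can occur.

Step 8
Reactants: 11 triethylsilyl ether
Product: 13 silyl-protected bicyclic dienone, via bicyclic tertiary carbinol 12 (not isolated)
Conditions: t-BuLi (2.1 equiv), THF, −78 °C; then 1 M HCl, THF, 0 °C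
Reagents that add atoms: none
Why: Bromine–lithium exchange gives an alkenyllithium that adds 7-exo-trig to the vinylogous-ester carbonyl, and acid then hydrolyses the enol ether and dehydrates the carbinol (Stork–Danheiser enone transposition), closing the seven-membered ring and installing the C2=C1–C10=C14 diene without touching C5–C7.

Step 9
Reactants: 13 silyl-protected bicyclic dienone
Product: 14 C4 Mannich base of 13
Conditions: LiN(SiMe3)2, THF, −78 °C; then Me2N+=CH2 I−, −78 to 0 °C
Reagents that add atoms: N,N-dimethylmethyleneiminium iodide (Eschenmoser's salt), C=[N+](C)C.[I-]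
Why: Kinetic α′-deprotonation of the enone at C4 (not at the γ-hydrogens) and Mannich alkylation anti to the C5 substituent installs C15 as a masked methylene, the new C4 centre being lost again in step 16.

Step 10
Reactants: 14 C4 Mannich base
Product: 15 amino alcohol diene (free C6–OH and terminal alkyne)
Conditions: Bu4NF, AcOH, THF, 0 °C
Reagents that add atoms: none
Why: Buffered fluoride desilylation cleaves the O–Si and C(sp)–Si bonds while acetic acid keeps the β-amino ketone protonated and the γ-hydrogen at C5 unenolised.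

Step 11
Reactants: 16 dehydrocostus lactone
Product: 17 3-epizaluzanin C (3α-hydroxy)
Conditions: SeO2 (30 mol %), t-BuOOH, CH2Cl2, rt
Reagents that add atoms: tert-butyl hydroperoxide, CC(C)(C)OO
Why: Selenium dioxide allylic oxidation (ene reaction then 2,3-sigmatropic shift) should hydroxylate C3 from the convex α-face, and the C3 configuration is irrelevant because the next step removes it.

Step 12
Reactants: 17 3-epizaluzanin C
Product: 18 dehydrozaluzanin C
Conditions: Dess–Martin periodinane, CH2Cl2, rt
Reagents that add atoms: none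
Why: Dess–Martin oxidation of the allylic alcohol gives the exocyclic enone without isomerising the three methylene groups.

Step 13
Reactants: 15 amino alcohol diene; 18 dehydrozaluzanin C
Product: 19 Diels–Alder adduct (C1=C10, H-2 α)
Conditions: 18 (3 equiv), BHT, toluene, 50 °C
Reagents that add atoms: none
Why: Thermal [4+2] cycloaddition of the s-cis-locked diene with the exocyclic enone, C14 bonding to the enone β-carbon C15′: the dienophile reacts through its convex α-face with the ketone endo, on the diene face anti to the C6–C8 bridge (the face of H-5), which sets the spiro centre C4′ and C2.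

Step 14
Reactants: 19 Diels–Alder adduct
Product: 20 conjugated enone (C1=C2, H-10 α)
Conditions: Et3N (0.3 equiv), toluene, 0 °C to rt
Reagents that add atoms: none
Why: Amine-mediated 1,3-prototropic shift (β,γ- to α,β-enone isomerisation): in toluene the ammonium dienolate should stay a contact ion pair and return the proton taken from the α-face of C2 to the α-face of C10 (suprafacial), the still lactone-free seven-membered ring being able to twist to accept it.

Step 15
Reactants: 20 conjugated enone
Product: 21 bis-lactone Mannich base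
Conditions: PdCl2 (5 mol %), SnCl2 (5 mol %), PPh3 (10 mol %), CO (7 atm), MeCN, 65 °C
Reagents that add atoms: carbon monoxide, [C-]#[O+]
Why: Under CO the divalent palladium catalyst is alkoxycarbonylated by the C6 hydroxyl; the O6–C(=O)–Pd unit then adds syn across the pendant C11≡C13 triple bond by intramolecular migratory insertion, which forms the C11–C12 bond and closes the lactone, and protonolysis of the alkenyl–palladium bond releases the exocyclic methylene and the catalyst. The closest known reaction type is the palladium-catalysed cyclocarbonylation of trans-2-ethynylcycloalkanols (homopropargylic alcohols) to trans-fused α-methylene-γ-butyrolactones. The one ring closed is the five-membered lactone, in a 5-exo-dig mode. No stereocentre is created: C6 and C7 were fixed in steps 3–6 and their trans relationship enforces the trans ring fusion. The step needs chemoselectivity for the single terminal alkyne over the three alkenes and exo over endo insertion, which the O6–C6–C7–C11 tether and the inertness of 1,1-disubstituted and conjugated alkenes toward the acylpalladium should secure; the existing α-methylene lactone is the same group the reaction itself produces. Closing this ring last keeps the seven-membered ring flexible during step 14.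

Step 16
Reactants: 21 bis-lactone Mannich base
Product: 23 target dimer, via trimethylammonium iodide 22 (not isolated)
Conditions: MeI, CH2Cl2, rt; then aqueous NaHCO3, rt
Reagents that add atoms: none
Why: N-Methylation followed by mild-base E1cB (Hofmann-type) elimination of trimethylamine from the β-ammonium ketone unveils the C4=C15 methylene, hydrogencarbonate being too weak to enolise toward C5 or C10.

**Compound list**

1 | 2,3-dibromoprop-1-ene | C=C(Br)CBr | starting material
2 | allylmagnesium bromide | C=CC[Mg]Br | starting material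
3 | 2-bromohexa-1,5-diene | C=CCCC(Br)=C | intermediate
4 | (Z)-but-2-ene-1,4-diol | OC/C=C\CO | starting material
5 | (2E)-6-bromohepta-2,6-dien-1-ol | OC/C=C/CCC(Br)=C | intermediate
6 | [(2S,3S)-3-(3-bromobut-3-en-1-yl)oxiran-2-yl]methanol | OC[C@@H]1O[C@H]1CCC(Br)=C | intermediate
7 | (2R,3S)-6-bromo-3-[(trimethylsilyl)ethynyl]hept-6-ene-1,2-diol | OC[C@H](O)[C@H](C#C[Si](C)(C)C)CCC(Br)=C | intermediate
8 | (2S)-5-bromo-2-[(trimethylsilyl)ethynyl]hex-5-enal | O=C[C@H](C#C[Si](C)(C)C)CCC(Br)=C | intermediate
9 | 3-ethoxycyclopent-2-en-1-one | CCOC1=CC(=O)CC1 | starting material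
10 | (5S)-5-{(1S,2S)-5-bromo-1-hydroxy-2-[(trimethylsilyl)ethynyl]hex-5-en-1-yl}-3-ethoxycyclopent-2-en-1-one | CCOC1=CC(=O)[C@@H](C1)[C@@H](O)[C@H](C#C[Si](C)(C)C)CCC(Br)=C | intermediate
11 | (5S)-5-{(1S,2S)-5-bromo-1-(triethylsilyloxy)-2-[(trimethylsilyl)ethynyl]hex-5-en-1-yl}-3-ethoxycyclopent-2-en-1-one | CCOC1=CC(=O)[C@@H](C1)[C@@H](O[Si](CC)(CC)CC)[C@H](C#C[Si](C)(C)C)CCC(Br)=C | intermediate
12 | bicyclic tertiary carbinol: 3-ethoxy-1-hydroxy-2-ene with the seven-membered ring closed at C1–C10 (OH cis to H-5; 6α-OSiEt3, 7β-alkynyl, 10-methylidene); not isolated | CCOC1=C[C@]2(O)C(=C)CC[C@@H](C#C[Si](C)(C)C)[C@H](O[Si](CC)(CC)CC)[C@@H]2C1 | intermediate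
13 | 8-methylidene-4-(triethylsilyloxy)-5-[(trimethylsilyl)ethynyl]-3,3a,4,5,6,7-hexahydroazulen-2(8H)-one (guaiane H-5 β, O-6 α, C7-alkynyl β; H-5/H-6 cis, H-6/H-7 trans) | O=C1C=C2C(=C)CC[C@@H](C#C[Si](C)(C)C)[C@H](O[Si](CC)(CC)CC)[C@@H]2C1 | intermediate
14 | 3-[(dimethylamino)methyl] derivative of 13 (guaiane C4, aminomethyl β, H-4/H-5 trans) | CN(C)C[C@H]1C(=O)C=C2C(=C)CC[C@@H](C#C[Si](C)(C)C)[C@H](O[Si](CC)(CC)CC)[C@H]12 | intermediate
15 | 3-[(dimethylamino)methyl]-5-ethynyl-4-hydroxy-8-methylidene-3,3a,4,5,6,7-hexahydroazulen-2(8H)-one (same configuration as 14) | CN(C)C[C@H]1C(=O)C=C2C(=C)CC[C@@H](C#C)[C@H](O)[C@H]12 | intermediate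
16 | dehydrocostus lactone | C=C1CC[C@H]2C(=C)CC[C@H]3C(=C)C(=O)O[C@@H]3[C@H]21 | starting material
17 | 3-epizaluzanin C (3α-hydroxydehydrocostus lactone) | C=C1[C@H](O)C[C@H]2C(=C)CC[C@H]3C(=C)C(=O)O[C@@H]3[C@H]21 | intermediate
18 | dehydrozaluzanin C | C=C1C(=O)C[C@H]2C(=C)CC[C@H]3C(=C)C(=O)O[C@@H]3[C@H]21 | intermediate
19 | Diels–Alder adduct: spiro cyclohexene C2–C1=C10–C14–C15′–C4′, H-2 α, C2 on the α-face of the lower cyclopentanone; free 6α-OH, 7β-ethynyl, C4 aminomethyl | CN(C)C[C@H]1C(=O)[C@@H]2C3=C(CC[C@@H](C#C)[C@H](O)[C@H]13)CC[C@]21C(=O)C[C@H]2C(=C)CC[C@H]3C(=C)C(=O)O[C@@H]3[C@H]21 | intermediate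
20 | conjugated enone: C1=C2, H-10 α, H-5 β; free 6α-OH, 7β-ethynyl, C4 aminomethyl | CN(C)C[C@H]1C(=O)C2=C3[C@H](CC[C@@H](C#C)[C@H](O)[C@H]13)CC[C@]21C(=O)C[C@H]2C(=C)CC[C@H]3C(=C)C(=O)O[C@@H]3[C@H]21 | intermediate
21 | bis-lactone Mannich base (target with C4–CH2NMe2 in place of C4=CH2) | CN(C)C[C@H]1C(=O)C2=C3[C@H](CC[C@H]4C(=C)C(=O)O[C@@H]4[C@H]13)CC[C@]21C(=O)C[C@H]2C(=C)CC[C@H]3C(=C)C(=O)O[C@@H]3[C@H]21 | intermediate
22 | trimethylammonium iodide of 21; not isolated | C[N+](C)(C)C[C@H]1C(=O)C2=C3[C@H](CC[C@H]4C(=C)C(=O)O[C@@H]4[C@H]13)CC[C@]21C(=O)C[C@H]2C(=C)CC[C@H]3C(=C)C(=O)O[C@@H]3[C@H]21.[I-] | intermediate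
23 | target dimer CNP0221188.1 | C=C1C(=O)C2=C3[C@H](CC[C@H]4C(=C)C(=O)O[C@@H]4[C@H]13)CC[C@]21C(=O)C[C@H]2C(=C)CC[C@H]3C(=C)C(=O)O[C@@H]3[C@H]21 | target

**Count.** Total: 16 steps. Longest linear sequence: 14 steps (steps 1–10 and 13–16); steps 11–12 form the short second branch.

**Steps most likely to fail**

Step 14. The proton may not be returned to the hindered α-face of C10: the ion pair may leak and protonate on the open β-face, or C5 may epimerise, since the required twisted seven-membered ring is the less comfortable arrangement. The fallback sets C10 by a stereospecific palladium hydride transfer instead. It sets out from 19: aerobic γ-oxygenation of the dienolate (O2, Cu(OAc)2 cat., Et3N, then Me2S) should place a hydroxyl on the open β-face of C10 and give the 10β-hydroxy enone F1. Formylation of both hydroxyls (acetic formic anhydride, pyridine) gives the bis-formate F2. Pd(OAc)2/PBu3 in THF then ionises the tertiary allylic formate with inversion, and the hydride left on palladium after loss of CO2 is delivered to the α-face of C10 (allylic formate hydrogenolysis), giving the C6 formate F3. Mild methanolysis (KHCO3, MeOH) comes back to the route at 20.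

Step 15. The late cyclocarbonylation may suffer from thermal loss of dimethylamine from the Mannich base, phosphine addition to the acrylate units, or a slow insertion because the trans-lactone strains the twisted ring. The fallback makes the same C11–C12 bond with a radical. It sets out from 20: acylation of O6 with N-phthalimidoyl chlorooxalate (Et3N, CH2Cl2) gives the mixed oxalate F4. Visible-light photoreduction ([Ru(bpy)3](PF6)2, Hantzsch ester, CH2Cl2) should release the alkoxycarbonyl radical, which closes 5-exo-dig onto the alkyne; hydrogen-atom transfer to the vinyl radical comes back to the route at 21.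

Step 6. The basic enolate may enolise the α-alkynyl aldehyde (loss of configuration at C7), and the anti/Felkin double selection may be incomplete. The fallback forms the C5–C6 bond under Lewis-acid conditions. It sets out from 9, which is converted into its silyl dienol ether F5 (LiN(iPr)2, Me3SiCl, THF, −78 °C). F5 is added to 8 in a Mukaiyama aldol reaction (BF3·OEt2, CH2Cl2, −78 °C; open transition state, Felkin control retained) and comes back to the route at 10 after aqueous work-up.

**Further compounds**

F1 | step 14 | 10β-hydroxy enone (C1=C2, tertiary OH at C10 on the β-face; free 6α-OH) | CN(C)C[C@H]1C(=O)C2=C3[C@@](O)(CC[C@@H](C#C)[C@H](O)[C@H]13)CC[C@]21C(=O)C[C@H]2C(=C)CC[C@H]3C(=C)C(=O)O[C@@H]3[C@H]21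
F2 | step 14 | 6,10-bis-formate of F1 | CN(C)C[C@H]1C(=O)C2=C3[C@@](OC=O)(CC[C@@H](C#C)[C@H](OC=O)[C@H]13)CC[C@]21C(=O)C[C@H]2C(=C)CC[C@H]3C(=C)C(=O)O[C@@H]3[C@H]21
F3 | step 14 | C6 formate of 20 | CN(C)C[C@H]1C(=O)C2=C3[C@H](CC[C@@H](C#C)[C@H](OC=O)[C@H]13)CC[C@]21C(=O)C[C@H]2C(=C)CC[C@H]3C(=C)C(=O)O[C@@H]3[C@H]21
F4 | step 15 | O6 N-phthalimidoyl oxalate of 20 | CN(C)C[C@H]1C(=O)C2=C3[C@H](CC[C@@H](C#C)[C@H](OC(=O)C(=O)ON4C(=O)c5ccccc5C4=O)[C@H]13)CC[C@]21C(=O)C[C@H]2C(=C)CC[C@H]3C(=C)C(=O)O[C@@H]3[C@H]21
F5 | step 6 | 1-ethoxy-3-(trimethylsilyloxy)cyclopenta-1,3-diene | CCOC1=CC(O[Si](C)(C)C)=CC1
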